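**Strategy.** Drimane numbering is used. Ring B is assembled in one operation on an enantioenriched ring A ketone: its carbonyl carbon C5 and its only enolisable α-carbon C10 (C4 is quaternary) are joined to a four-carbon unit C6–C9. This unit is a dienylphosphonate mounted on (5R)-5-menthyloxybutenolide, which already carries C11 and C12. Conjugate addition forms C9–C10 and sets both centres. Intramolecular Horner–Wadsworth–Emmons olefination forms C5–C6 as an alkene, so the trans ring fusion is fixed only afterwards, when the 5α-hydroxyl is brought in through the α-epoxide. The acetal carbon becomes the C11 aldehyde, the lactone carbonyl the C12 aldehyde, and the p-coumarate is attached late.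

Key step: step 5

Remark: α is the face opposite the C10 methyl; C2 of compounds 3–5 is epimerisable and the acetal carbons made in step 8 are epimer mixtures, both without consequence; all compounds marked as starting materials are taken as purchasable.

Step 1
Reactants: 1 2,6,6-trimethylcyclohex-2-en-1-one; 2 bis(pinacolato)diboron
Product: 4 (2S,3R)-3-hydroxy-2,6,6-trimethylcyclohexan-1-one, via β-boryl ketone 3 (not isolated)
Conditions: CuCl (3 mol %), Josiphos-type ligand (enantiomer giving the 3R boronate), NaOtBu (cat.), MeOH, THF, rt; then NaBO3·4H2O, THF/H2O, rt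
Reagents that add atoms: sodium perborate, [Na+].[O-]OB=O
Why: Enantioselective conjugate borylation catalysed by monovalent copper sets the C–B centre as R by ligand-controlled delivery of boron to one face of the enone β-carbon (the α-centre is epimerisable and is erased in step 5), and stereoretentive perborate oxidation of the C–B bond then gives the 3R alcohol.

Step 2
Reactants: 4 (2S,3R)-3-hydroxy-2,6,6-trimethylcyclohexan-1-one
Product: 5 (2S,3R)-3-[(tert-butyldimethylsilyl)oxy]-2,6,6-trimethylcyclohexan-1-one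
Conditions: TBSCl, imidazole, DMF, 40 °C
Reagents that add atoms: tert-butyldimethylsilyl chloride, CC(C)(C)[Si](C)(C)Cl
Why: Standard imidazole-promoted silylation of the secondary alcohol touches no stereocentre, blocks retro-aldol or dehydration chemistry, and the bulky silyl ether later shields one face of the enolate.

Step 3
Reactants: 6 (5R)-5-[(1R,2S,5R)-menthyloxy]furan-2(5H)-one
Product: 8 (5R)-3-bromo-5-[(1R,2S,5R)-menthyloxy]furan-2(5H)-one, via trans-dibromide 7 (not isolated)
Conditions: Br2, CH2Cl2, 0 °C; then Et3N, 0 °C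
Reagents that add atoms: bromine, BrBr
Why: Bromine addition to the butenolide alkene followed by amine-induced E1cB loss of HBr (acidic α-hydrogen, β-bromide) is the usual route to α-bromobutenolides, and the acetal centre is not involved and should not epimerise on brief exposure to the amine at 0 °C.

Step 4
Reactants: 8 (5R)-3-bromo-5-[(1R,2S,5R)-menthyloxy]furan-2(5H)-one; 9 diethyl vinylphosphonate
Product: 10 diethyl {(E)-2-[(5R)-5-[(1R,2S,5R)-menthyloxy]-2-oxo-2,5-dihydrofuran-3-yl]vinyl}phosphonate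
Conditions: Pd(OAc)2 (5 mol %), P(o-tol)3, NaHCO3, Bu4NCl, DMF, 70 °C
Reagents that add atoms: none
Why: Heck reaction, in which zerovalent palladium inserts into the vinyl C–Br bond, the vinylphosphonate inserts at its unsubstituted carbon and syn β-hydride elimination gives the E-dienylphosphonate, while the weak inorganic base leaves the acetal centre untouched.

Step 5
Reactants: 5 (2S,3R)-3-[(tert-butyldimethylsilyl)oxy]-2,6,6-trimethylcyclohexan-1-one; 10 diethyl {(E)-2-[(5R)-5-[(1R,2S,5R)-menthyloxy]-2-oxo-2,5-dihydrofuran-3-yl]vinyl}phosphonate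
Product: 13 (11R)-1β-[(tert-butyldimethylsilyl)oxy]-11-[(1R,2S,5R)-menthyloxy]drima-5,7-dien-12,11-olide, via lithium enolate 11 (not isolated), via Michael adduct 12 (not isolated)
Conditions: LiN(iPr)2 (1.05 equiv), THF, −78 → −40 °C; then 10, −78 °C → rt
Reagents that add atoms: none
Why: LiN(iPr)2 removes the only α-hydrogen of 5 (C10–H) to give enolate 11, which adds through C10 to the butenolide β-carbon C9 of 10, so that the charge of adduct 12 is shared by the lactone enolate and the α-phosphoryl carbon C6; C6 then adds to the C5 carbonyl and the β-oxidophosphonate collapses with loss of lithium diethyl phosphate to give the C5=C6 bond. The closest known reaction type is the conjugate addition–intramolecular Wittig or Horner–Wadsworth–Emmons cyclohexadiene annulation of ketone enolates with butadienylphosphonium salts and dienylphosphonates (a Michael-initiated ring closure). Ring B (C5–C10) is closed by 6-exo-trig attack of C6 on the C5 carbonyl followed by syn elimination of phosphate. C10 is set by attack anti to the C1 silyloxy group, which is pseudoaxial to avoid A(1,2) strain with the C10 methyl, so the methyl ends cis to the C1 oxygen; C9 is set by attack on the butenolide face opposite the C11 menthyloxy group, the usual course of conjugate additions to 5-alkoxybutenolides, which gives 9α-H. The step needs attack at C9 and not at C7, which the double activation of C9 (β to the lactone carbonyl, vinylogous to phosphorus) secures, and it needs the congested C5 carbonyl to react, which is helped by the closure being intramolecular; because C5 becomes trigonal no ring-fusion centre is made here, which deliberately avoids the cis-fused ketol that an aldol closure onto ring A would give.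

Step 6
Reactants: 13 (11R)-1β-[(tert-butyldimethylsilyl)oxy]-11-[(1R,2S,5R)-menthyloxy]drima-5,7-dien-12,11-olide
Product: 14 (11R)-1β-[(tert-butyldimethylsilyl)oxy]-5α,6α-epoxy-11-[(1R,2S,5R)-menthyloxy]drim-7-en-12,11-olide
Conditions: mCPBA, NaHCO3, CH2Cl2, 0 °C
Reagents that add atoms: 3-chloroperbenzoic acid, OOC(=O)c1cccc(Cl)c1
Why: Prilezhaev epoxidation, in which the peracid selects the electron-rich γ,δ-alkene C5=C6 over the lactone-conjugated C7=C8 and attacks from the α-face, opposite the axial 10β- and 4β-methyl groups, which sets C5 (oxygen α, trans to the angular methyl) and C6.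

Step 7
Reactants: 14 (11R)-1β-[(tert-butyldimethylsilyl)oxy]-5α,6α-epoxy-11-[(1R,2S,5R)-menthyloxy]drim-7-en-12,11-olide
Product: 15 (11R)-1β-[(tert-butyldimethylsilyl)oxy]-5α-hydroxy-11-[(1R,2S,5R)-menthyloxy]drim-7-en-12,11-olide
Conditions: Pd2(dba)3·CHCl3 (2.5 mol %), PBu3, HCO2H, Et3N, 1,4-dioxane, rt
Reagents that add atoms: none
Why: Palladium-catalysed formate hydrogenolysis of a vinyl epoxide, in which zerovalent palladium ionises the allylic C6–O bond to a π-allyl complex over C6–C8 and hydride from the palladium formate is delivered to C6 so that C7=C8 stays conjugated with the lactone; the C5–O bond is never broken, so the 5α-hydroxyl keeps the epoxide configuration.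

Step 8
Reactants: 15 (11R)-1β-[(tert-butyldimethylsilyl)oxy]-5α-hydroxy-11-[(1R,2S,5R)-menthyloxy]drim-7-en-12,11-olide
Product: 17 1β-[(tert-butyldimethylsilyl)oxy]-11,12-dimethoxy-11,12-epoxydrim-7-en-5α-ol, via lactol 16 (not isolated)
Conditions: iBu2AlH (2.5 equiv), CH2Cl2, −78 °C; then MeOH, PPTS, rt
Reagents that add atoms: methanol, CO
Why: Partial reduction of the lactone by iBu2AlH at −78 °C (stable tetrahedral aluminate) gives the lactol, and acid-catalysed acetal exchange in methanol through the ring oxocarbenium ions converts the lactol and the menthyl acetal into the cyclic bis(methyl acetal), a base-stable masked 1,4-dialdehyde, while C9 is untouched and the two acetal centres are formed as mixtures that step 11 removes.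

Step 9
Reactants: 17 1β-[(tert-butyldimethylsilyl)oxy]-11,12-dimethoxy-11,12-epoxydrim-7-en-5α-ol
Product: 18 11,12-dimethoxy-11,12-epoxydrim-7-ene-1β,5α-diol
Conditions: Bu4NF, THF, 50 °C
Reagents that add atoms: none
Why: Fluoride-induced desilylation, driven by the strong Si–F bond, frees the 1β-hydroxyl without touching the acetals, the tertiary alcohol or any stereocentre.

Step 10
Reactants: 18 11,12-dimethoxy-11,12-epoxydrim-7-ene-1β,5α-diol; 19 (E)-4-acetoxycinnamic acid
Product: 21 1β-[(E)-4-acetoxycinnamoyloxy]-11,12-dimethoxy-11,12-epoxydrim-7-en-5α-ol, via acid chloride 20 (not isolated)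
Conditions: 19, (COCl)2, DMF (cat.), CH2Cl2, 0 °C → rt, concentrate; then 18, DMAP, pyridine, CH2Cl2, 40 °C
Reagents that add atoms: none
Why: DMAP-catalysed acylation through the acylpyridinium ion acylates the only reactive hydroxyl, the secondary 1β-OH (the tertiary 5α-OH is inert), with retention at C1 because its C–O bond is not broken and with the E-alkene carried through from 19.

Step 11
Reactants: 21 1β-[(E)-4-acetoxycinnamoyloxy]-11,12-dimethoxy-11,12-epoxydrim-7-en-5α-ol
Product: 23 1β-[(E)-p-coumaroyloxy]-5α-hydroxydrim-7-ene-11,12-dial (CNP0323926.1), via phenol bis-acetal 22 (not isolated)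
Conditions: K2CO3, MeOH, 0 °C; then 1 M HCl, THF, rt
Reagents that add atoms: water, O
Why: Base-mediated methanolysis removes the aryl acetate much faster than the hindered conjugated C1 ester, and mild aqueous acid then hydrolyses the cyclic bis-acetal to the 11,12-dialdehyde (acetal hydrolysis), conditions under which the base-labile C9 centre and the tertiary alcohol are expected to survive.

**Compound list**

1 | 2,6,6-trimethylcyclohex-2-en-1-one | CC1=CCCC(C)(C)C1=O | starting material
2 | bis(pinacolato)diboron | CC1(C)OB(OC1(C)C)B1OC(C)(C)C(C)(C)O1 | starting material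
3 | (2S,3R)-2,6,6-trimethyl-3-(4,4,5,5-tetramethyl-1,3,2-dioxaborolan-2-yl)cyclohexan-1-one (C2 epimerisable) | CC1(C)CC[C@@H](B2OC(C)(C)C(C)(C)O2)[C@H](C)C1=O | intermediate
4 | (2S,3R)-3-hydroxy-2,6,6-trimethylcyclohexan-1-one (trans; C2 epimerisable) | CC1(C)CC[C@@H](O)[C@H](C)C1=O | intermediate
5 | (2S,3R)-3-[(tert-butyldimethylsilyl)oxy]-2,6,6-trimethylcyclohexan-1-one | CC1(C)CC[C@@H](O[Si](C)(C)C(C)(C)C)[C@H](C)C1=O | intermediate
6 | (5R)-5-{[(1R,2S,5R)-2-isopropyl-5-methylcyclohexyl]oxy}furan-2(5H)-one | O=C1C=C[C@H](O[C@@H]2C[C@H](C)CC[C@H]2C(C)C)O1 | starting material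
7 | (5R)-3,4-dibromo-5-[(1R,2S,5R)-menthyloxy]dihydrofuran-2(3H)-one (trans-dibromide, C3/C4 not assigned) | O=C1C(Br)C(Br)[C@H](O[C@@H]2C[C@H](C)CC[C@H]2C(C)C)O1 | intermediate
8 | (5R)-3-bromo-5-[(1R,2S,5R)-menthyloxy]furan-2(5H)-one | O=C1C(Br)=C[C@H](O[C@@H]2C[C@H](C)CC[C@H]2C(C)C)O1 | intermediate
9 | diethyl vinylphosphonate | C=CP(=O)(OCC)OCC | starting material
10 | diethyl {(E)-2-[(5R)-5-[(1R,2S,5R)-menthyloxy]-2-oxo-2,5-dihydrofuran-3-yl]vinyl}phosphonate | O=C1C(/C=C/P(=O)(OCC)OCC)=C[C@H](O[C@@H]2C[C@H](C)CC[C@H]2C(C)C)O1 | intermediate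
11 | lithium enolate of 5 (C10=C5 enolate, 1R silyl ether) | CC1(C)CC[C@@H](O[Si](C)(C)C(C)(C)C)C(C)=C1O[Li] | intermediate
12 | Michael adduct, lithium salt: ring A ketone bonded through C10 (methyl β) to C9 (9α-H) of the (11R)-menthyloxy lactone, charge shared by the lactone enolate and C6 | CC1(C)CC[C@@H](O[Si](C)(C)C(C)(C)C)[C@](C)([C@H]2[C@H](O[C@@H]3C[C@H](C)CC[C@H]3C(C)C)OC(O[Li])=C2/C=C/P(=O)(OCC)OCC)C1=O | intermediate
13 | (11R)-1β-[(tert-butyldimethylsilyl)oxy]-11-[(1R,2S,5R)-menthyloxy]drima-5,7-dien-12,11-olide (9α-H, 10β-CH3, lactone C=O at C12) | CC1(C)CC[C@@H](O[Si](C)(C)C(C)(C)C)[C@]2(C)[C@H]3[C@H](O[C@@H]4C[C@H](C)CC[C@H]4C(C)C)OC(=O)C3=CC=C12 | intermediate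
14 | (11R)-1β-[(tert-butyldimethylsilyl)oxy]-5α,6α-epoxy-11-[(1R,2S,5R)-menthyloxy]drim-7-en-12,11-olide | CC1(C)CC[C@@H](O[Si](C)(C)C(C)(C)C)[C@]2(C)[C@H]3[C@H](O[C@@H]5C[C@H](C)CC[C@H]5C(C)C)OC(=O)C3=C[C@@H]4O[C@]124 | intermediate
15 | (11R)-1β-[(tert-butyldimethylsilyl)oxy]-5α-hydroxy-11-[(1R,2S,5R)-menthyloxy]drim-7-en-12,11-olide | CC1(C)CC[C@@H](O[Si](C)(C)C(C)(C)C)[C@]2(C)[C@H]3[C@H](O[C@@H]4C[C@H](C)CC[C@H]4C(C)C)OC(=O)C3=CC[C@@]12O | intermediate
16 | (11R)-1β-[(tert-butyldimethylsilyl)oxy]-11-[(1R,2S,5R)-menthyloxy]-11,12-epoxydrim-7-ene-5α,12-diol (lactol, C12 epimers) | CC1(C)CC[C@@H](O[Si](C)(C)C(C)(C)C)[C@]2(C)[C@H]3[C@H](O[C@@H]4C[C@H](C)CC[C@H]4C(C)C)OC(O)C3=CC[C@@]12O | intermediate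
17 | 1β-[(tert-butyldimethylsilyl)oxy]-11,12-dimethoxy-11,12-epoxydrim-7-en-5α-ol (9α-H; C11/C12 epimer mixture) | CC1(C)CC[C@@H](O[Si](C)(C)C(C)(C)C)[C@]2(C)[C@H]3C(OC)OC(OC)C3=CC[C@@]12O | intermediate
18 | 11,12-dimethoxy-11,12-epoxydrim-7-ene-1β,5α-diol (C11/C12 epimer mixture) | CC1(C)CC[C@@H](O)[C@]2(C)[C@H]3C(OC)OC(OC)C3=CC[C@@]12O | intermediate
19 | (E)-4-acetoxycinnamic acid | CC(=O)Oc1ccc(/C=C/C(=O)O)cc1 | starting material
20 | (E)-4-acetoxycinnamoyl chloride | CC(=O)Oc1ccc(/C=C/C(=O)Cl)cc1 | intermediate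
21 | 1β-[(E)-4-acetoxycinnamoyloxy]-11,12-dimethoxy-11,12-epoxydrim-7-en-5α-ol (C11/C12 epimer mixture) | CC1(C)CC[C@@H](OC(=O)/C=C/c2ccc(OC(C)=O)cc2)[C@]2(C)[C@H]3C(OC)OC(OC)C3=CC[C@@]12O | intermediate
22 | 1β-[(E)-4-hydroxycinnamoyloxy]-11,12-dimethoxy-11,12-epoxydrim-7-en-5α-ol (C11/C12 epimer mixture) | CC1(C)CC[C@@H](OC(=O)/C=C/c2ccc(O)cc2)[C@]2(C)[C@H]3C(OC)OC(OC)C3=CC[C@@]12O | intermediate
23 | 1β-[(E)-p-coumaroyloxy]-5α-hydroxydrim-7-ene-11,12-dial (9α-H, 10β-CH3), CNP0323926.1 | CC1(C)CC[C@@H](OC(=O)/C=C/c2ccc(O)cc2)[C@]2(C)[C@@H](C=O)C(C=O)=CC[C@@]12O | target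

**Step count.** Total: 11 steps. Longest linear sequence: 9 steps (steps 1, 2, 5–11; the branch through steps 3 and 4 is equally long).

**Steps most likely to fail**

Step 5 (key step). The hindered tetrasubstituted enolate may lose silyloxide by β-elimination or transfer a proton to the butenolide without adding to it, or the phosphonate-stabilised anion may fail to olefinate the carbonyl flanked by two quaternary carbons. The fallback sets out from 8 and 5 and comes back at 13; it makes the two bonds in separate operations by a Robinson-type sequence. Stille coupling of 8 with tributyl(1-ethoxyvinyl)stannane [PdCl2(PPh3)2, toluene, 90 °C] should give the enol ether (5R)-3-(1-ethoxyvinyl)-5-(menthyloxy)furan-2(5H)-one F1, which dilute aqueous HCl hydrolyses to the 3-acetylbutenolide F2. This doubly activated acceptor should take up enolate 11 (from 5) at −78 °C under the same facial control to give the Michael adduct, a β-keto lactone, F3. Its dianion [LiN(iPr)2, 2.2 equiv] should add through the methyl carbon C6 to the C5 carbonyl to give the ketol F4, which is dehydrated (TsOH, benzene, reflux) to the enolised 7-oxo-5-ene, the dienol F5. Triflation of the enol (PhNTf2, Et3N) gives the dienyl triflate F6, and palladium-catalysed formate reduction [Pd(OAc)2, PPh3, HCO2H, Bu3N, DMF, 60 °C] removes the triflate to give 13.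

Step 7. Hydride may be transferred to the more substituted allyl terminus C8, which would leave a deconjugated 6-ene, or the π-allyl complex may collapse by β-hydride loss to a dienol. The fallback sets out from 14 and comes back at 17; it replaces the palladium step by direct hydride opening and a redox detour. LiAlH4 (THF, 0 °C) should open the epoxide by trans-diaxial attack at C6 and reduce the acetal-lactone to the 11,12-diol, giving 1β-[(tert-butyldimethylsilyl)oxy]drim-7-ene-5α,11,12-triol F7. Swern oxidation [(COCl)2, DMSO, Et3N, −78 °C] should give the dialdehyde 1β-[(tert-butyldimethylsilyl)oxy]-5α-hydroxydrim-7-ene-11,12-dial F8, and MeOH/PPTS converts it into the cyclic bis(methyl acetal) 17.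

Step 10. Acylation of the neopentyl-type secondary alcohol may stall, or acetyl may be transferred from the aryl acetate to the alcohol. The fallback sets out from 18 and comes back at 22; it builds the cinnamate on the alcohol in two stages. Heating 18 with Meldrum's acid (toluene, 100 °C) should give the malonic half ester 1β-(carboxyacetoxy)-11,12-dimethoxy-11,12-epoxydrim-7-en-5α-ol F9. Knoevenagel–Doebner condensation of F9 with 4-hydroxybenzaldehyde (pyridine, piperidine cat., 80 °C) should give the E-configured p-coumarate 22 directly, and the acid stage of step 11 then completes the route.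

Further compounds
F1 | step 5 | (5R)-3-(1-ethoxyvinyl)-5-[(1R,2S,5R)-menthyloxy]furan-2(5H)-one | C=C(OCC)C1=C[C@H](O[C@@H]2C[C@H](C)CC[C@H]2C(C)C)OC1=O
F2 | step 5 | (5R)-3-acetyl-5-[(1R,2S,5R)-menthyloxy]furan-2(5H)-one | CC(=O)C1=C[C@H](O[C@@H]2C[C@H](C)CC[C@H]2C(C)C)OC1=O
F3 | step 5 | Michael adduct: ring A ketone of 5 bonded through C10 to C9 of the (11R)-menthyloxy lactone carrying the C7 acetyl group on C8 (C8 epimerisable) | CC1(C)CC[C@@H](O[Si](C)(C)C(C)(C)C)[C@](C)([C@H]2[C@H](O[C@@H]3C[C@H](C)CC[C@H]3C(C)C)OC(=O)C2C(C)=O)C1=O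
F4 | step 5 | (11R)-1β-[(tert-butyldimethylsilyl)oxy]-5-hydroxy-11-[(1R,2S,5R)-menthyloxy]-7-oxodriman-12,11-olide (C5 and C8 not assigned) | CC1(C)CC[C@@H](O[Si](C)(C)C(C)(C)C)[C@]2(C)[C@H]3[C@H](O[C@@H]4C[C@H](C)CC[C@H]4C(C)C)OC(=O)C3C(=O)CC12O
F5 | step 5 | (11R)-1β-[(tert-butyldimethylsilyl)oxy]-7-hydroxy-11-[(1R,2S,5R)-menthyloxy]drima-5,7-dien-12,11-olide (enol form of the 7-oxo-5-ene) | CC1(C)CC[C@@H](O[Si](C)(C)C(C)(C)C)[C@]2(C)[C@H]3[C@H](O[C@@H]4C[C@H](C)CC[C@H]4C(C)C)OC(=O)C3=C(O)C=C12
F6 | step 5 | (11R)-1β-[(tert-butyldimethylsilyl)oxy]-11-[(1R,2S,5R)-menthyloxy]-7-(trifluoromethanesulfonyloxy)drima-5,7-dien-12,11-olide | CC1(C)CC[C@@H](O[Si](C)(C)C(C)(C)C)[C@]2(C)[C@H]3[C@H](O[C@@H]4C[C@H](C)CC[C@H]4C(C)C)OC(=O)C3=C(OS(=O)(=O)C(F)(F)F)C=C12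
F7 | step 7 | 1β-[(tert-butyldimethylsilyl)oxy]drim-7-ene-5α,11,12-triol | CC1(C)CC[C@@H](O[Si](C)(C)C(C)(C)C)[C@]2(C)[C@@H](CO)C(CO)=CC[C@@]12O
F8 | step 7 | 1β-[(tert-butyldimethylsilyl)oxy]-5α-hydroxydrim-7-ene-11,12-dial | CC1(C)CC[C@@H](O[Si](C)(C)C(C)(C)C)[C@]2(C)[C@@H](C=O)C(C=O)=CC[C@@]12O
F9 | step 10 | 1β-(carboxyacetoxy)-11,12-dimethoxy-11,12-epoxydrim-7-en-5α-ol (C11/C12 epimer mixture) | CC1(C)CC[C@@H](OC(=O)CC(=O)O)[C@]2(C)[C@H]3C(OC)OC(OC)C3=CC[C@@]12O
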